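**Retrosynthesis**
- The target is 6-geranyl-(2R,3R)-aromadendrin, a trans-dihydroflavonol. The SMILES gives geranyl at C6 between the 5-OH and 7-OH, C8 as CH, and 2R,3R (2,3-trans).
- Disconnect the C6–geranyl bond as a photochemical O→C [1,3] geranyl shift from a 5-O-geranyl ether. The 5-O has only one free ortho position (C6), because the other ortho carbon is C4a.
- Disconnect the 3-OH as a Rubottom hydroxylation of the flavanone silyl enol ether. It is delivered anti to the 2-aryl group, so C2 sets C3.
- Both stereocenters trace to (S)-naringenin, whose C2 is retained; (2S)-flavanone corresponds to (2R)-dihydroflavonol because the CIP priorities change. No rings are formed, since the chromanone is already present.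

**Assumptions:** (S)-naringenin is taken as commercial (cheap, from naringin). The target is taken as the natural 2,3-trans (2R,3R) dihydroflavonol, as the SMILES shows.

---

**Step 1**
Reactants: 1 (S)-naringenin; 2 tert-butyldimethylsilyl chloride (TBSCl)
Product: 3 (2S)-7,4'-bis-O-TBS-naringenin
Conditions: TBSCl (2.2 equiv), imidazole (4 equiv), DMF, 0 °C → rt, 12 h
Reagents that add atoms: TBSCl, CC(C)(C)[Si](C)(C)Cl
Why: Silyl protection of the two non-chelated phenols; the 5-OH is hydrogen-bonded to C4=O and stays free. C2 is an untouched sp3 C–H under mild imidazole conditions, so it is retained.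

**Step 2**
Reactants: 3 bis-TBS naringenin; 4 geranyl bromide
Product: 5 (2S)-5-O-geranyl-7,4'-bis-O-TBS-naringenin
Conditions: geranyl bromide (1.5 equiv), K2CO3 (3 equiv), KI (cat.), dry acetone, 50 °C, 16 h
Reagents that add atoms: geranyl bromide, CC(C)=CCC/C(C)=C/CBr
Why: Williamson ether synthesis (SN2 at the primary allylic carbon) on the chelated 5-OH; the weak base in dry acetone leaves the aryl TBS ethers intact and does not enolize C3, so C2 is not racemized.

**Step 3**
Reactants: 5 5-O-geranyl flavanone; 6 TBSOTf
Product: 7 (2S)-4-(TBSO)-2-aryl-2H-chromene (silyl enol ether)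
Conditions: TBSOTf (1.5 equiv), Et3N (3 equiv), CH2Cl2, 0 °C, 1 h; rapid cold filtration through Et3N-deactivated silica, used immediately
Reagents that add atoms: TBSOTf, CC(C)(C)[Si](C)(C)OS(=O)(=O)C(F)(F)F
Why: Soft enolization (Mukaiyama-type silyl enol ether formation) with no free 5-OH to quench the base. No lithium enolate is formed, so no E1cB ring opening/racemization. C2 stays sp3.

**Step 4**
Reactants: 7 silyl enol ether; 8 dimethyldioxirane (DMDO)
Product: 9 (2R,3R)-3,7,4'-tris-O-TBS-5-O-geranyl-aromadendrin
Conditions: DMDO (1.05 equiv, ~0.07 M in acetone), CH2Cl2, −78 °C → rt, 2 h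
Reagents that add atoms: DMDO, CC1(C)OO1 (transfers one O)
Why: Rubottom oxidation. The enol ether is far more electron-rich than the trisubstituted geranyl alkene, so it is epoxidized chemoselectively at −78 °C. The oxidant attacks the face anti to the pseudo-axial 2-aryl group. The siloxy-epoxide then opens with 1,4-silyl migration to the α-silyloxy ketone, giving 3-OTBS trans to 2-Ar (2R,3R), with C2 unchanged.

**Step 5**
Reactants: 9 5-O-geranyl tris-TBS ketol
Product: 10 (2R,3R)-6-geranyl-3,7,4'-tris-O-TBS-aromadendrin (free chelated 5-OH)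
Conditions: hν (300 nm, Rayonet or flow photoreactor), degassed cyclohexane (5 mM), 15 °C, Ar, 2–4 h
Reagents that add atoms: none
Why: Proposed new method: homolysis of the weak ArO–CH2 bond of the excited chromanone gives a caged 5-aryloxyl/geranyl radical pair, and recombination at the sole ortho carbon (C6) followed by dienone tautomerization gives the 6-geranyl-5-hydroxy product. The closest known reaction is the photo-Claisen/photo-Fries [1,3] O→C shift of aryl allyl ethers. This is not established for a geranyl ether on a polyoxygenated 3-silyloxy-chromanone. Geranyl enters at C6 with no branched (linalyl-type) product, which thermal [3,3] Claisen would give. The product's 5-OH/C4=O chelate dissipates excitation energy by excited-state proton transfer, so it resists further photolysis. C2 and C3 are not involved, so their configurations are retained.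

**Step 6**
Reactants: 10 tris-TBS 6-geranyl compound
Product: 11 Bonnaniol, (2R,3R)-6-geranyl-3,5,7,4'-tetrahydroxyflavanone
Conditions: HF·pyridine, pyridine, THF, 0 °C → rt, 24 h (plastic vessel), then aq. NaHCO3 quench
Reagents that add atoms: none (only H is added)
Why: Fluoride/HF desilylation of both aryl TBS ethers and the secondary 3-OTBS. The buffered, non-basic medium avoids retro-oxa-Michael ring opening and C3 epimerization, and the geranyl alkene and stereocenters are untouched.

---

**Compound list**

| # | Name | SMILES | Role |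
|---|---|---|---|
| 1 | (S)-Naringenin | O=C1C[C@@H](c2ccc(O)cc2)Oc2cc(O)cc(O)c21 | starting material |
| 2 | TBSCl | CC(C)(C)[Si](C)(C)Cl | starting material |
| 3 | (2S)-7,4'-bis-O-TBS-naringenin | O=C1C[C@@H](c2ccc(O[Si](C)(C)C(C)(C)C)cc2)Oc2cc(O[Si](C)(C)C(C)(C)C)cc(O)c21 | intermediate |
| 4 | Geranyl bromide | CC(C)=CCC/C(C)=C/CBr | starting material |
| 5 | (2S)-5-O-geranyl-7,4'-bis-O-TBS-naringenin | O=C1C[C@@H](c2ccc(O[Si](C)(C)C(C)(C)C)cc2)Oc2cc(O[Si](C)(C)C(C)(C)C)cc(OC/C=C(\C)CCC=C(C)C)c21 | intermediate |
| 6 | TBSOTf | CC(C)(C)[Si](C)(C)OS(=O)(=O)C(F)(F)F | starting material |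
| 7 | (2S)-4-TBSO-2-aryl-2H-chromene enol ether | CC(C)(C)[Si](C)(C)OC1=C[C@@H](c2ccc(O[Si](C)(C)C(C)(C)C)cc2)Oc2cc(O[Si](C)(C)C(C)(C)C)cc(OC/C=C(\C)CCC=C(C)C)c21 | intermediate |
| 8 | Dimethyldioxirane | CC1(C)OO1 | starting material (reagent) |
| 9 | (2R,3R)-3,7,4'-tris-O-TBS-5-O-geranyl-aromadendrin | c1c(O[Si](C)(C)C(C)(C)C)cc2c(c1OC/C=C(\C)CCC=C(C)C)C(=O)[C@H](O[Si](C)(C)C(C)(C)C)[C@@H](c1ccc(O[Si](C)(C)C(C)(C)C)cc1)O2 | intermediate |
| 10 | (2R,3R)-6-geranyl-3,7,4'-tris-O-TBS-aromadendrin | CC(C)=CCC/C(C)=C/Cc1c(O[Si](C)(C)C(C)(C)C)cc2c(c1O)C(=O)[C@H](O[Si](C)(C)C(C)(C)C)[C@@H](c1ccc(O[Si](C)(C)C(C)(C)C)cc1)O2 | intermediate |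
| 11 | Bonnaniol | CC(C)=CCC/C(C)=C/Cc1c(O)cc2c(c1O)C(=O)[C@H](O)[C@@H](c1ccc(O)cc1)O2 | target |

---

**Total steps:** 6 (steps 3 and 4 can be telescoped in one pot). **Longest linear sequence:** 6, from (S)-naringenin.

**Three steps most likely to fail**
1. **Step 5, photochemical [1,3] geranyl shift (the proposed new step).** Risks are C8 (para) recombination, geranyl E/Z scrambling, and loss of the geranyl group as geranyl-derived fragments.
   - Fallback (known chemistry): remove the geranyl ether from 9 with Pd(PPh3)4/morpholine to give the 5-OH tris-TBS ketol. Then do ortho-iodination (NIS, with HPLC separation of the C6 iodide) and Fe(acac)3-catalyzed Kumada coupling with geranylmagnesium chloride.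
2. **Step 4, DMDO Rubottom.** Risks are competing epoxidation of the geranyl alkene and cis/trans selectivity at C3.
   - Fallback: reorder so the hydroxylation precedes any alkene. Tri-silylate naringenin including 5-O (TBSOTf, 2,6-lutidine), run the Rubottom oxidation on that substrate, selectively cleave the chelated 5-OTBS, and then geranylate (step 2 chemistry).
3. **Step 2, geranylation of the chelated 5-OH.** Risks are sluggish alkylation and base-induced C2 racemization.
   - Fallback: neutral Pd-catalyzed Tsuji–Trost O-geranylation of 3 with geranyl methyl carbonate (Pd(PPh3)4, THF), which avoids base entirely.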